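## Retrosynthetic overview

1. The trione ring is numbered as in the name of the target: C1 ring C=O, C2 butanoyl-bearing, C3 C–OH, C4 CMe2, C5 C–OH, C6 CH2-bearing. Last disconnection: the C2–butanoyl bond, a C-acylation of the only free ring CH of the trione.
2. Key disconnection: ring bonds C2–C3 and C4–C5. C3/C4 come from dimethylketene, C1/C2 from the acetyl group and C5/C6 from the lactone C=O and α-carbon of a 3-acetyl-3,4-dihydrocoumarin. C4–C5 is formed last and closes the ring.
3. Enabling feature: the phenol oxygen on the aromatic carbon ortho to the bridging CH2 is joined to C5 through that carbon, the CH2-bearing aromatic carbon, the CH2 and C6. C5 can therefore be stored as the carbonyl of a six-membered aryl lactone (a temporary dihydrocoumarin ring, absent from the target) whose cleavage returns this phenol. C4 lies between two carbonyl-level carbons, so it can arrive as the carbon of the enolate formed when a carbanion adds to dimethylketene.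
4. The lactone comes from Knoevenagel condensation/lactonization of 3-butanoyl-2,6-dihydroxy-4-methoxybenzaldehyde with ethyl acetoacetate, then hydrogenation. The aldehyde comes from mono-methylation and C-butanoylation of 2,4,6-trihydroxybenzaldehyde, whose free ring positions are equivalent by symmetry at the acylation stage.
5. Order of rings: aromatic ring bought; temporary lactone ring (step 3); carbocyclic trione ring (step 6), closed as the lactone ring is opened.

Key step: step 6

Remark: the target and the triones on the way are keto–enol tautomer mixtures; one tautomer is drawn for each, and the target has no stereocentre.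

## Route

Step 1
Reactants: 1 2,4,6-trihydroxybenzaldehyde
Product: 2 2,6-dihydroxy-4-methoxybenzaldehyde
Conditions: MeI (1.0 equiv), NaHCO3 (1.1 equiv), DMF, 40 °C
Reagents that add atoms: iodomethane, CI
Why: Williamson etherification under weak-base control; the 4-OH, para to the formyl group, is the most acidic hydroxyl and the only one not held in a hydrogen bond to the C=O, so it should be methylated selectively.

Step 2
Reactants: 2 2,6-dihydroxy-4-methoxybenzaldehyde
Product: 3 3-butanoyl-2,6-dihydroxy-4-methoxybenzaldehyde
Conditions: PrCOCl (1.1 equiv), Sc(OTf)3 (10 mol %), toluene/MeNO2, 100 °C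
Reagents that add atoms: butanoyl chloride, CCCC(=O)Cl
Why: Friedel–Crafts acylation by O-acylation and Fries rearrangement; the two free ring positions of 2 are equivalent by symmetry, each ortho to OH and OMe and para to the other OH, so the regiochemistry is unambiguous and the first acyl group deactivates the ring against a second.

Step 3
Reactants: 3 3-butanoyl-2,6-dihydroxy-4-methoxybenzaldehyde; 4 ethyl acetoacetate
Product: 5 3-acetyl-6-butanoyl-5-hydroxy-7-methoxy-2H-chromen-2-one
Conditions: piperidine (cat.), EtOH, reflux
Reagents that add atoms: none
Why: Knoevenagel condensation followed by lactonization, the classical 3-acetylcoumarin synthesis; the hydroxyl flanked by CHO and butanoyl stays chelated to the ketone, so the other ortho-hydroxyl should close the lactone, and since step 6 reopens this lactone to the free phenol the choice of hydroxyl does not change the structure reached after step 6.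

Step 4
Reactants: 5 3-acetyl-6-butanoyl-5-hydroxy-7-methoxy-2H-chromen-2-one
Product: 6 3-acetyl-6-butanoyl-5-hydroxy-7-methoxy-3,4-dihydro-2H-chromen-2-one (racemic)
Conditions: H2 (1 atm), 10% Pd/C, EtOAc, rt
Reagents that add atoms: none
Why: catalytic hydrogenation of the electron-poor C3=C4 bond of an alkylidene β-keto lactone, which is reduced far more easily than the chelated aryl ketone; the C3 centre is formed racemic and enolizable, which does not matter because it becomes sp2 in step 6.

Step 5
Reactants: 7 2,2,4,4-tetramethylcyclobutane-1,3-dione
Product: 8 dimethylketene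
Conditions: flash pyrolysis, 600 °C, quartz tube, N2 stream; condensate trapped at −78 °C, diluted with THF, used at once under argon
Reagents that add atoms: none
Why: thermal [2+2] cycloreversion of the ketene dimer, the reverse of the dimerization of dimethylketene, in which each molecule of 7 should split into two molecules of 8 with no protic or electrophilic by-product.

Step 6
Reactants: 6 3-acetyl-6-butanoyl-5-hydroxy-7-methoxy-3,4-dihydro-2H-chromen-2-one; 8 dimethylketene
Product: 10 2-[(3-butanoyl-2,6-dihydroxy-4-methoxyphenyl)methyl]-3,5-dihydroxy-4,4-dimethylcyclohexa-2,5-dien-1-one, via ketene adduct 9 (not isolated)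
Conditions: LiN(i-Pr)2 (LDA, 4.2 equiv), THF, −78 → −30 °C; then 8 (1.05 equiv), −78 °C → rt; aq. HCl, 0 °C
Reagents that add atoms: none
Why: Proposed new method: the tetralithio form of 6 (phenoxide, β-keto lactone enolate, aryl-ketone enolate and the CH2 carbanion of the acetyl group) should add through the carbanion, its last-formed and most basic site, to the carbonyl carbon of 8, which creates the fully substituted enolate O–C(=CMe2) only at the future gem-dimethyl carbon without any deprotonation of a tertiary C–H (adduct 9). This enolate carbon then attacks the lactone carbonyl in a 6-(enolendo)-exo-trig Claisen closure (or adds to the acylketene that arises if the β-keto lactone enolate first expels the aryloxide), the aryloxide leaves, and the new cyclohexane-1,3,5-trione is drained as its enolate, which makes the formation of the quaternary carbon irreversible. Closest known reaction types are the γ-acylation of β-keto ester dianions, the regiospecific generation of enolates by addition of carbanions to ketenes, the Claisen cyclization of polyketo ester polyanions to acylphloroglucinols and the Baker–Venkataraman O-to-C acyl transfer from aryl esters. One carbocycle is closed while the temporary lactone ring is opened, no stereocentre is formed and the labile C3 centre of 6 becomes sp2. The step needs attack of 8 at the acetyl carbanion rather than at the delocalized enolates, the phenoxide or diisopropylamine, which the basicity gap, one equivalent of 8 and −78 °C should secure, and it needs C- rather than O-acylation in the closure, which is favoured because an enol ester next to the tethered aryloxide can revert whereas the C-acylated trione enolate cannot.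

Step 7
Reactants: 10 2-[(3-butanoyl-2,6-dihydroxy-4-methoxyphenyl)methyl]-3,5-dihydroxy-4,4-dimethylcyclohexa-2,5-dien-1-one
Product: 11 2-butanoyl-6-[(3-butanoyl-2,6-dihydroxy-4-methoxyphenyl)methyl]-3,5-dihydroxy-4,4-dimethylcyclohexa-2,5-dien-1-one (target)
Conditions: PrCO2H (1.05 equiv), DCC (1.1 equiv), DMAP (0.2 equiv), CH2Cl2, 0 °C → rt
Reagents that add atoms: butanoic acid, CCCC(=O)O
Why: carbodiimide-mediated O-acylation of the strongly acidic trione enol followed by DMAP-catalysed O-to-C acyl migration (Fries-type rearrangement of an enol ester, the standard route to 2-acylcyclohexane-1,3-diones) should place the acyl group on the only free ring CH; it is done last because a butanoyl group on C2 before step 6 would make C2–H the most acidic site and quench the ketene-derived enolate.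

## Compound list

1 | 2,4,6-trihydroxybenzaldehyde | O=Cc1c(O)cc(O)cc1O | starting material
2 | 2,6-dihydroxy-4-methoxybenzaldehyde | COc1cc(O)c(C=O)c(O)c1 | intermediate
3 | 3-butanoyl-2,6-dihydroxy-4-methoxybenzaldehyde | CCCC(=O)c1c(OC)cc(O)c(C=O)c1O | intermediate
4 | ethyl acetoacetate | CCOC(=O)CC(C)=O | starting material
5 | 3-acetyl-6-butanoyl-5-hydroxy-7-methoxy-2H-chromen-2-one | CCCC(=O)c1c(OC)cc2oc(=O)c(C(C)=O)cc2c1O | intermediate
6 | 3-acetyl-6-butanoyl-5-hydroxy-7-methoxy-3,4-dihydro-2H-chromen-2-one (racemic, labile centre) | CCCC(=O)c1c(OC)cc2OC(=O)C(C(C)=O)Cc2c1O | intermediate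
7 | 2,2,4,4-tetramethylcyclobutane-1,3-dione | CC1(C)C(=O)C(C)(C)C1=O | starting material
8 | dimethylketene | CC(C)=C=O | intermediate
9 | 6-butanoyl-5-hydroxy-3-(3-hydroxy-4-methylpent-3-enoyl)-7-methoxy-3,4-dihydro-2H-chromen-2-one, present as its lithium polyenolate (racemic, not isolated) | CCCC(=O)c1c(OC)cc2OC(=O)C(C(=O)CC(O)=C(C)C)Cc2c1O | intermediate
10 | 2-[(3-butanoyl-2,6-dihydroxy-4-methoxyphenyl)methyl]-3,5-dihydroxy-4,4-dimethylcyclohexa-2,5-dien-1-one | CCCC(=O)c1c(OC)cc(O)c(CC2=C(O)C(C)(C)C(O)=CC2=O)c1O | intermediate
11 | 2-butanoyl-6-[(3-butanoyl-2,6-dihydroxy-4-methoxyphenyl)methyl]-3,5-dihydroxy-4,4-dimethylcyclohexa-2,5-dien-1-one | CCCC(=O)C1=C(O)C(C)(C)C(O)=C(Cc2c(O)cc(OC)c(C(=O)CCC)c2O)C1=O | target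

## Step count and risks

Total steps: 7. Longest linear sequence: 6 (steps 1, 2, 3, 4, 6, 7; step 5 prepares the ketene).

**Step 6 (key step).** The closure may go through the enolate oxygen instead of carbon, ending in an enol lactone. The ketene may be captured by the aryl-ketone enolate, a phenoxide oxygen or diisopropylamine. Proton transfer may move the enolate away from the gem-dimethyl carbon before it closes.
Fallback, known chemistry, setting out from 3 and coming back at 10: commercial 1-(2,4,6-trihydroxyphenyl)ethan-1-one would be C-methylated twice at one ring carbon (NaOMe, MeI, MeOH, 0 °C → rt), the acetyl group blocking a third ring position against over-alkylation, to give acetylfilicinic acid F1. Deacetylation of F1 (aq. H2SO4, 80 °C), a retro-Friedel–Crafts/retro-Claisen cleavage of the 2-acyl trione, should give filicinic acid F2. F2, used in excess because its two ring CH sites are equivalent, would be joined to aldehyde 3 by three-component reductive alkylation (L-proline cat., Hantzsch ester, CH2Cl2/EtOH, rt). This is a Knoevenagel condensation to the alkylidene trione with conjugate reduction in the same flask. It should give 10, which continues with step 7.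

**Step 2.** The formyl group may be lost by ipso-attack of the acylating agent, the aldehyde may condense with the new ketone under acid, or the reaction may stop at the aryl ester.
Fallback, setting out from 2 and coming back at 11: the aromatic butanoyl group is postponed. Aldehyde 2 and 4 (piperidine, EtOH) should give 3-acetyl-5-hydroxy-7-methoxycoumarin F3, a single lactone by symmetry. Hydrogenation (H2, Pd/C) should give the dihydrocoumarin F4. The annulation of step 6 with one equivalent less base, since no aryl ketone is present, should pass through ketene adduct F5 to the trione F6. Twofold C-butanoylation of F6 (butanoic anhydride, BF3·OEt2, 60 °C), once on the trione CH and once on one of the two equivalent aromatic CH positions, should then give 11.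

**Step 7.** Acylation may occur on a phenolic oxygen, a second acyl group may be taken up, or the O-to-C migration may stay incomplete.
Fallback, setting out from 3 and coming back at 11: the butanoyl group is placed on the trione before the bridge is made. Commercial 1-(2,4,6-trihydroxyphenyl)butan-1-one would be dearomatized by twofold C-methylation (NaOMe, MeI, MeOH) to butanoylfilicinic acid F7. Reductive alkylation of F7 with aldehyde 3 (L-proline cat., Hantzsch ester, CH2Cl2/EtOH, rt) should give 11 directly.

Further compounds
F1 | step 6 | 2-acetyl-3,5-dihydroxy-4,4-dimethylcyclohexa-2,5-dien-1-one (acetylfilicinic acid) | CC(=O)C1=C(O)C(C)(C)C(O)=CC1=O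
F2 | step 6 | 3,5-dihydroxy-4,4-dimethylcyclohexa-2,5-dien-1-one (filicinic acid) | CC1(C)C(O)=CC(=O)C=C1O
F3 | step 2 | 3-acetyl-5-hydroxy-7-methoxy-2H-chromen-2-one | CC(=O)c1cc2c(O)cc(OC)cc2oc1=O
F4 | step 2 | 3-acetyl-5-hydroxy-7-methoxy-3,4-dihydro-2H-chromen-2-one (racemic) | CC(=O)C1Cc2c(O)cc(OC)cc2OC1=O
F5 | step 2 | 5-hydroxy-3-(3-hydroxy-4-methylpent-3-enoyl)-7-methoxy-3,4-dihydro-2H-chromen-2-one, as its lithium polyenolate (racemic, not isolated) | COc1cc(O)c2CC(C(=O)CC(O)=C(C)C)C(=O)Oc2c1
F6 | step 2 | 2-[(2,6-dihydroxy-4-methoxyphenyl)methyl]-3,5-dihydroxy-4,4-dimethylcyclohexa-2,5-dien-1-one | COc1cc(O)c(CC2=C(O)C(C)(C)C(O)=CC2=O)c(O)c1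
F7 | step 7 | 2-butanoyl-3,5-dihydroxy-4,4-dimethylcyclohexa-2,5-dien-1-one (butanoylfilicinic acid) | CCCC(=O)C1=C(O)C(C)(C)C(O)=CC1=O
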